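At 5.0 min this flask passes to you, so here is what stands in it and what I expect.

| flask | X | Q | E | remark | time |
|---|---|---|---|---|---|
| maple | 0.050 M | 0.030 M | 0.025 M | the very flask that is asked about, followed so far |  |
| flask | 0.050 M | 0.0300 M | 0.0250 M |  | 5.0 min |

- maple (time / min: J / %): 0.333: 8.7; 1.00: 16.7; 2.00: 21.9; 2.50: 23.2; 4.00: 24.5; 5.00: 25.6

(readings scatter by 0.5 percentage points)

- removed J is counted in
- what was read earlier has a scatter of 0.5 percentage points, one standard deviation
- additions bring no volume worth counting

- zeta: at 5.0 min take out 90% of the J then present, then wait 5.0 min
- theta: at 5.0 min add X, 50.0% of the amount charged, then wait 5.0 min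
- delta: at 5.0 min add Q, 100% of the amount charged, then wait 5.0 min
- eta: change nothing and wait 5.0 min more

* J, in percent of the X first charged, at 5.0 min
* what to do for the largest gain in J; "none" if nothing gains more than 2 percentage points (zeta / theta / delta / eta / none)
* J present, with what was taken out counted in, in percent of the X first charged, after zeta
* J present, with what was taken out counted in, in percent of the X first charged, after eta

J gains 8.7% of the X in the first 0.333 min, but 1.1 percentage points between 4.00 min and 5.00 min. J holds 25.6% of the X, so at most 74.4% of the X is left. Q and E were both charged below X, and these readings can't say which of them holds J back.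

So I carry one number, read with its scatter. The yield on Q is 0.427: J made so far per Q charged. If Q is what holds J back, delta buys at that yield, up to 26 points of the X. E can't be added, so delta is my call. I expect J near 25.6% now. Don't take J out and don't add X: neither brings Q, so if Q is what holds J back, I expect neither to pass the 2 points that counts.

The forecast differs on the choice: J 25.2% now, best none, 25.5% after zeta, 25.6% after eta. Its ground: “None of the options adds E”.

The flask gives J 24.9% now, best delta, 25.6% after zeta and 25.4% after eta.

    X + E → Z (k = 0.0918 M⁻¹ s⁻¹)
    X + Q → J (k = 0.210 M⁻¹ s⁻¹)
    Q + J → L (k = 0.132 M⁻¹ s⁻¹)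
    E + Q → D (k = 0.617 M⁻¹ s⁻¹)

Delta gains 13 points, against 0.76 points for zeta, 0.75 points for theta and 0.49 points for eta. That is about half of my 26 points. At 5.00 min this flask holds 2.0% of its Q and 14% of its E, and Q, the limiting reagent, is first to run out. The neighbour charged with 0.085 M of X keeps the same Q. The yield on Q gives it 15.1% of its X. It reaches 19.4%, which is above that, with 0.35% of its Q left.

(Readings and results stem from a simulated flask from invented constants, and the scatter is random.)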